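- At the first reading of Tuesday's run, 25.0 s after the start, side product A already stands at 4.7% against a later mean of 6.78%, so by these scattered readings 69.3% of it is made by then.

| setting | Tuesday's | Monday's | Saturday's | cedar | ash | alder | elm |
|---|---|---|---|---|---|---|---|
| substrate | 1 mM | 1 mM | 1 mM | 1.0 mM | 1.0 mM (fed, over 80 s) | 1.0 mM | 1.0 mM |
| partner | 2 equiv | 2 equiv | 2 equiv | 2.00 equiv | 2.00 equiv | 2.00 equiv | 2.00 equiv |
| rival reagent | 2 equiv | 1.3 equiv | 3 equiv | 2.00 equiv (fed, over 8.0 s) | 2.00 equiv | 2.00 equiv (fed, over 80 s) | 2.00 equiv |
| remark | run made earlier | run made earlier | run made earlier | all else is in the flask from the start; the feed brings no volume worth counting | all else is in the flask from the start; the feed brings no volume worth counting | all else is in the flask from the start; the feed brings no volume worth counting | everything together at the start |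
| time |  |  |  | 2.0 min | 2.0 min | 2.0 min | 2.0 min |

- Tuesday's (time / s: target / %, side product A / %): 25.0: 14.0, 4.7; 50.0: 19.3, 5.7; 80.0: 17.8, 7.1; 90.0: 19.0, 7.6; 120: 18.2, 6.7
- Monday's (time / min: target / %, side product A / %): 0.200: 9.7, 3.1; 0.667: 17.0, 3.3; 1.00: 17.5, 6.0; 1.50: 17.1, 5.9; 2.50: 19.3, 5.2
- Saturday's (time / min: target / %, side product A / %): 0.200: 9.5, 5.1; 0.333: 11.9, 6.1; 0.667: 16.1, 7.5; 1.33: 18.1, 7.5; 2.50: 18.4, 8.0

(standard deviation of a reading: 1 percentage point)

- the flask that comes out highest in share of target in target plus side product A, or "all alike" when all lie within 1.5 percentage points (cedar / ash / alder / elm / all alike)
- share of target in target plus side product A at the end, cedar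
- share of target in target plus side product A at the end, ash
- share of target in target plus side product A at the end, alder
- share of target in target plus side product A at the end, elm

- the numbers in the tables scatter with a standard deviation of 1 percentage point

- With the main step alone, substrate and partner give target, and the share of target in target plus side product A (the selectivity) stands at 100%. Tuesday's target levels off at a mean of 18.6%, and the last readings of Monday's and Saturday's runs, 19.3% and 18.4%, lie close to it despite their different rival loadings.
- Adding substrate with rival reagent to side product A brings the share down to 73.3% on Tuesday's charges. A rival reagent that lasted should make side product A follow its charge, but between Monday's and Saturday's runs the charge grows by a factor of 2.31 and the last three readings of side product A by a factor of 1.35.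
- A further step is read here as a loss of the rival reagent, which would leave it a short working window, taken roughly from that first reading of Tuesday's run as 25.0 s. The readings do not prove that it is the rival reagent, rather than the substrate, that stops acting; this reckoning assumes so.
- This reckoning then holds that window against the feed time of ash, 80 s. The overlap is the fraction of the substrate charge fed in by the time the window closes, window over feed time, 0.312 for ash.
- In ash the window is shorter than the feed, so this reckoning scales side product A by the overlap to 2.12%. With the target level held, this reckoning puts the share of ash at 89.8%.
- Cedar, alder and elm hold their whole substrate charge from the start, so their overlap is one whenever the window closes, and this reckoning keeps them near 73.3%.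
- The forecast names alder: cedar 75% (72% to 78%), ash 73% (68% to 79%), alder 83% (77% to 88%), elm 73% (71% to 75.5%). For ash it holds that “feeding substrate changes little if the paths are first-order in substrate”, and there and on alder it differs from the reckoning above.
- The flasks give cedar 71.1%, ash 89.3%, alder 72.8% and elm 72.5%, so ash comes out highest.

    substrate + rival reagent → side product A (k = 4.90 L mol⁻¹ s⁻¹)
    2 rival reagent → homo dimer (k = 90.0 L mol⁻¹ s⁻¹)
    substrate + target → side product B (k = 50.0 L mol⁻¹ s⁻¹)
    substrate + partner → target (k = 5.90 L mol⁻¹ s⁻¹)

- Ash ends with side product A at 2.11% against 6.73% in elm, a ratio of 0.314 beside the overlap of 0.312. The neighbouring flask is ash with 0.60 mM of substrate, equivalents and time held. With the window carried over unchanged, its overlap stays 0.312, and since both products are counted in percent of the charge, the reckoning again gives 89.8%. That neighbour gives 87.6%, with target at 16.8%, side product A at 2.39% and substrate still at 44.7%.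

The runs were generated by integration from invented constants, noise included.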